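The carbocycle is disconnected at C5–C6. In the cyclohexane ring C5–C6–C7–C22–C21–C20 the acetoxy carbon C5 and the ether carbon C7 (methyl C8, bridging O9) stand 1,3 across the C6 methylene, so C5 is taken back to an aldehyde and C6=C7(C8) to an isopropenyl group. One Me2AlCl-promoted type 2 carbonyl-ene reaction then forms C5–C6, closes the six-membered ring, sets the C5 carbinol and leaves a C7=C8 methylene on which the oxepane bridge is later closed. Its substrate is a 5-methylhex-5-enal bearing the finished bromotetrahydropyran on C20, a triethylsilyl ether on O9 and a tert-butyldimethylsilyl ether on the C22 oxygen.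

Key step: step 15

Remark: atoms are numbered in the order of the target SMILES (acetate C1–O4; carbocycle C5, C6, C7, C22, C21, C20; methyl C8; bridging ether O9; pyran C10, C11, C12, C14, O17, C18 with Br13 and methyls C15, C16, C19; hydroxyl O23), and the allylboration of step 1 is assumed to follow the sense of induction established for aryl and alkenyl aldehydes.

Step 1
Reactants: 1 methacrolein; 2 allylboronic acid pinacol ester
Product: 4 (R)-2-methylhexa-1,5-dien-3-ol, via O-boryl pinacol ester 3 (not isolated)
Conditions: (R)-TRIP [(R)-3,3′-bis(2,4,6-triisopropylphenyl)-1,1′-binaphthyl-2,2′-diyl hydrogen phosphate] (5 mol %), toluene, −30 °C; aqueous work-up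
Reagents that add atoms: none
Why: Chiral phosphoric acid-catalysed asymmetric allylboration runs through a closed chair transition state in which the acid binds the boronate oxygen and the formyl hydrogen, so allyl transfer to the re face of the enal should set C22 as R.

Step 2
Reactants: 4 (R)-2-methylhexa-1,5-dien-3-ol
Product: 5 (R)-3-(tert-butyldimethylsilyloxy)-2-methylhexa-1,5-diene
Conditions: TBSCl, imidazole, DMF, rt
Reagents that add atoms: tert-butyldimethylsilyl chloride, CC(C)(C)[Si](C)(C)Cl
Why: Standard silylation of a secondary allylic alcohol, which also places a bulky group next to the 1,1-disubstituted alkene for the selectivity of step 3.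

Step 3
Reactants: 5 (R)-3-(tert-butyldimethylsilyloxy)-2-methylhexa-1,5-diene
Product: 7 (R)-4-(tert-butyldimethylsilyloxy)-5-methylhex-5-en-1-ol, via alkyl(disiamyl)borane 6 (not isolated)
Conditions: Sia2BH (from BH3·SMe2 and 2-methylbut-2-ene), THF, 0 °C; then NaOH, H2O2, 0 °C to rt
Reagents that add atoms: hydrogen peroxide, OO
Why: Hydroboration–oxidation with a hindered dialkylborane is anti-Markovnikov and should strongly prefer the unhindered monosubstituted alkene over the 1,1-disubstituted alkene flanked by the silyloxy carbon, leaving C22 untouched.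

Step 4
Reactants: 7 (R)-4-(tert-butyldimethylsilyloxy)-5-methylhex-5-en-1-ol
Product: 8 (R)-4-(tert-butyldimethylsilyloxy)-5-methylhex-5-enoic acid
Conditions: TEMPO (cat.), PhI(OAc)2, MeCN–H2O, rt
Reagents that add atoms: water, O
Why: Oxoammonium (TEMPO) catalysed oxidation takes the primary alcohol through the aldehyde hydrate to the acid and tolerates the alkene and the silyl ether.

Step 5
Reactants: 8 (R)-4-(tert-butyldimethylsilyloxy)-5-methylhex-5-enoic acid; 9 (S)-4-benzyloxazolidin-2-one
Product: 11 (S)-4-benzyl-3-[(R)-4-(tert-butyldimethylsilyloxy)-5-methylhex-5-enoyl]oxazolidin-2-one, via mixed pivalic anhydride 10 (not isolated)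
Conditions: PivCl, Et3N, THF, −20 °C; then 9, LiCl, rt
Reagents that add atoms: none
Why: N-Acylation of the oxazolidinone through the mixed anhydride under LiCl/Et3N activation is the usual entry to Evans imides and touches no stereocentre.

Step 6
Reactants: 12 methyl (S)-oxirane-2-carboxylate; 13 2-methylprop-1-enylmagnesium bromide
Product: 14 methyl (S)-2-hydroxy-5-methylhex-4-enoate
Conditions: CuI (10 mol %), THF, −40 °C; aqueous quench
Reagents that add atoms: none
Why: Copper-catalysed Grignard opening of a glycidic ester is an SN2 attack at the unsubstituted epoxide carbon, so the chiral-pool stereocentre becomes C10 (S) unchanged and the C12=C14 alkene is in place.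

Step 7
Reactants: 14 methyl (S)-2-hydroxy-5-methylhex-4-enoate
Product: 15 methyl (S)-5-methyl-2-(triethylsilyloxy)hex-4-enoate
Conditions: TESCl, imidazole, CH2Cl2, 0 °C
Reagents that add atoms: chlorotriethylsilane, CC[Si](CC)(CC)Cl
Why: Silylation of the α-hydroxy ester puts on O9 a non-chelating ether that is more labile than the C22 silyl ether, which steps 11, 15 and 16 rely on.

Step 8
Reactants: 15 methyl (S)-5-methyl-2-(triethylsilyloxy)hex-4-enoate
Product: 16 (S)-5-methyl-2-(triethylsilyloxy)hex-4-enal
Conditions: i-Bu2AlH, CH2Cl2, −78 °C; then MeOH, aq. potassium sodium tartrate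
Reagents that add atoms: none
Why: Low-temperature i-Bu2AlH reduction of an α-silyloxy ester stops at the aldehyde stage through the stable tetrahedral aluminium hemiacetal, and the α-stereocentre should survive if the crude aldehyde is used at once.

Step 9
Reactants: 11 (S)-4-benzyl-3-[(R)-4-(tert-butyldimethylsilyloxy)-5-methylhex-5-enoyl]oxazolidin-2-one; 16 (S)-5-methyl-2-(triethylsilyloxy)hex-4-enal
Product: 19 syn-aldol imide (10S 18S 20S 22R), via Z boron enolate 17 (not isolated), via boron aldolate 18 (not isolated)
Conditions: Bu2BOTf, i-Pr2NEt, CH2Cl2, −78 to 0 °C; 16, −78 to 0 °C; then pH 7 buffer, MeOH, H2O2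
Reagents that add atoms: none
Why: Evans syn aldol reaction, in which the Z boron enolate reacts through a Zimmerman–Traxler chair on the face away from the benzyl group of the (S)-auxiliary and so sets C20; the configuration of the C18 carbinol does not matter because step 10 oxidises it.

Step 10
Reactants: 19 syn-aldol imide
Product: 20 β-keto imide (10S 20S 22R) with the C18 ketone
Conditions: Dess–Martin periodinane, NaHCO3, CH2Cl2, 0 °C to rt
Reagents that add atoms: none
Why: Dess–Martin oxidation of an Evans aldol adduct gives the β-keto imide, whose C20 hydrogen is held in the plane of the dicarbonyl unit by allylic strain and should therefore not epimerise.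

Step 11
Reactants: 20 β-keto imide
Product: 21 tertiary alcohol imide (10S 18S 20S 22R) carrying the C19 methyl on C18
Conditions: MeMgBr, CeCl3, THF, −78 °C; AcOH quench at −78 °C
Reagents that add atoms: methylmagnesium bromide, C[Mg]Br
Why: Chelation-controlled organocerium addition to an α-substituted β-keto carbonyl compound, in which the metal bridges the ketone and imide carbonyls and methyl enters C18 anti to the C21 branch on C20; this is also the Felkin–Anh face with respect to the non-chelating C10 silyloxy group, so both elements should give 18S while the weakly basic reagent spares the imide.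

Step 12
Reactants: 21 tertiary alcohol imide
Product: 22 bromotetrahydropyranyl imide (10S 12S 18S 20S 22R)
Conditions: 2,4,4,6-tetrabromocyclohexa-2,5-dienone (TBCO), MeNO2, 0 °C, dark
Reagents that add atoms: 2,4,4,6-tetrabromocyclohexa-2,5-dienone, O=C1C(Br)=CC(Br)(Br)C=C1Br
Why: Bromoetherification (6-endo, Markovnikov), in which the C18 hydroxyl opens the bromonium ion of the trisubstituted alkene at C14 anti to bromine through a chair with the branched C20 substituent and bromine equatorial and the C10 silyloxy group axial, which should set C12 as S; the isopropenyl alkene is less nucleophilic because of its allylic silyloxy group and has no hydroxyl within reach.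

Step 13
Reactants: 22 bromotetrahydropyranyl imide
Product: 23 primary alcohol (10S 12S 18S 20R 22R) with C5 as CH2OH
Conditions: LiBH4, MeOH (1 equiv), Et2O, 0 °C
Reagents that add atoms: none
Why: Reductive cleavage of the N-acyl oxazolidinone with LiBH4 gives the primary alcohol and returns the auxiliary, while the hindered secondary bromide and the silyl ethers should be inert at 0 °C.

Step 14
Reactants: 23 primary alcohol
Product: 24 aldehyde (10S 12S 18S 20S 22R), the cyclisation substrate
Conditions: Dess–Martin periodinane, NaHCO3, CH2Cl2, 0 °C; used without chromatography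
Reagents that add atoms: none
Why: Buffered Dess–Martin oxidation forms the aldehyde under neutral conditions, which avoids epimerisation at C20 and β-elimination of the C18 ether.

Step 15
Reactants: 24 aldehyde
Product: 25 3-methylenecyclohexanol (5S 10S 12S 18S 20R 22R)
Conditions: Me2AlCl (2 equiv), CH2Cl2, −78 to −40 °C; aq. potassium sodium tartrate
Reagents that add atoms: none
Why: Me2AlCl coordinates the C5 aldehyde and the isopropenyl group reacts as the ene in a closed six-centre array, C6 bonding to C5 while a hydrogen of the C8 methyl passes to the aluminium-bound oxygen, which gives the aluminium alkoxide of 25 with the double bond moved to C7=C8. The closest known reaction type is the alkylaluminium halide-promoted type 2 intramolecular carbonyl-ene cyclisation of 2-substituted 5-methylhex-5-enals to 3-methylenecyclohexanols. The carbocycle C5–C6–C7–C22–C21–C20 closes as a six-membered chair, exo-trig at the carbonyl carbon, with both ene carbons C6 and C7 inside the new ring and the new alkene exocyclic. The new stereocentre C5 is controlled by this chair: the pyranyl group on C20 sits equatorial, the C22 silyloxy group is then axial, and the carbonyl oxygen has to be axial to reach the C8 hydrogen, so the hydroxyl should emerge cis to the C20 substituent (5S). The step needs this cis relationship and an intact C20 centre; the concerted hydrogen transfer secures the first, the low temperature and the proton-scavenging Me2AlCl the second, and the silyl ether on O9 blocks the five-membered lactol and offers aluminium no second binding site.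

Step 16
Reactants: 25 3-methylenecyclohexanol
Product: 26 diol (5S 10S 12S 18S 20R 22R) with free C5 and C10 hydroxyls
Conditions: PPTS (cat.), MeOH–CH2Cl2, 0 °C
Reagents that add atoms: none
Why: Acid-catalysed methanolysis distinguishes the triethylsilyl ether from the bulkier tert-butyldimethylsilyl ether, so only O9 is freed; the C5 hydroxyl is left unacylated because an axial C5 acetate could capture the C7 cation of step 17 through a six-membered acyloxonium ion.

Step 17
Reactants: 26 diol
Product: 28 bridged alcohol (5S 7R 10S 12S 18S 20R 22R), via alkylmercuric trifluoroacetate 27 (not isolated)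
Conditions: Hg(OCOCF3)2, CH2Cl2, 0 °C; then NaBH4, aq. NaOH, THF, 0 °C
Reagents that add atoms: none
Why: Intramolecular oxymercuration–demercuration, in which divalent mercury activates C7=C8 and the C10 hydroxyl adds at the more substituted carbon C7 on the only face it can reach, that of the C20 substituent, which closes the oxepane ring (7-exo) across a boat cyclohexane and sets C7 as R; borohydride then replaces mercury on C8 by hydrogen and should leave the secondary bromide alone.

Step 18
Reactants: 28 bridged alcohol
Product: 29 C5 acetate (5S 7R 10S 12S 18S 20R 22R)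
Conditions: Ac2O, DMAP, pyridine, CH2Cl2, rt
Reagents that add atoms: acetic anhydride, CC(=O)OC(C)=O
Why: DMAP-catalysed acetylation meets a single free hydroxyl, the C5 alcohol, since the C22 oxygen is still silylated.

Step 19
Reactants: 29 C5 acetate
Product: 30 CNP0247588.2 (5S 7R 10S 12S 18S 20R 22R)
Conditions: HF·pyridine, THF, rt
Reagents that add atoms: none
Why: Fluoride-driven desilylation (Si–F bond formation) under mildly acidic conditions frees the C22 hydroxyl and should not affect the acetate, the bromide or the two tertiary ethers.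

Compound list
1 | methacrolein | CC(=C)C=O | starting material
2 | allylboronic acid pinacol ester | C=CCB1OC(C)(C)C(C)(C)O1 | starting material
3 | O-boryl pinacol ester of 4 | C=C(C)[C@H](OB1OC(C)(C)C(C)(C)O1)CC=C | intermediate
4 | (R)-2-methylhexa-1,5-dien-3-ol | C=C(C)[C@H](O)CC=C | intermediate
5 | (R)-3-(tert-butyldimethylsilyloxy)-2-methylhexa-1,5-diene | C=C(C)[C@H](O[Si](C)(C)C(C)(C)C)CC=C | intermediate
6 | [(R)-4-(tert-butyldimethylsilyloxy)-5-methylhex-5-enyl]bis(3-methylbutan-2-yl)borane | C=C(C)[C@H](O[Si](C)(C)C(C)(C)C)CCCB(C(C)C(C)C)C(C)C(C)C | intermediate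
7 | (R)-4-(tert-butyldimethylsilyloxy)-5-methylhex-5-en-1-ol | C=C(C)[C@H](O[Si](C)(C)C(C)(C)C)CCCO | intermediate
8 | (R)-4-(tert-butyldimethylsilyloxy)-5-methylhex-5-enoic acid | C=C(C)[C@H](O[Si](C)(C)C(C)(C)C)CCC(=O)O | intermediate
9 | (S)-4-benzyloxazolidin-2-one | O=C1N[C@@H](Cc2ccccc2)CO1 | starting material
10 | mixed anhydride of 8 and pivalic acid | C=C(C)[C@H](O[Si](C)(C)C(C)(C)C)CCC(=O)OC(=O)C(C)(C)C | intermediate
11 | (S)-4-benzyl-3-[(R)-4-(tert-butyldimethylsilyloxy)-5-methylhex-5-enoyl]oxazolidin-2-one | C=C(C)[C@H](O[Si](C)(C)C(C)(C)C)CCC(=O)N1[C@@H](Cc2ccccc2)COC1=O | intermediate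
12 | methyl (S)-oxirane-2-carboxylate (methyl (S)-glycidate) | COC(=O)[C@@H]1CO1 | starting material
13 | 2-methylprop-1-enylmagnesium bromide | CC(C)=C[Mg]Br | starting material
14 | methyl (S)-2-hydroxy-5-methylhex-4-enoate | COC(=O)[C@@H](O)CC=C(C)C | intermediate
15 | methyl (S)-5-methyl-2-(triethylsilyloxy)hex-4-enoate | COC(=O)[C@@H](O[Si](CC)(CC)CC)CC=C(C)C | intermediate
16 | (S)-5-methyl-2-(triethylsilyloxy)hex-4-enal | O=C[C@@H](O[Si](CC)(CC)CC)CC=C(C)C | intermediate
17 | (Z)-dibutylboron enolate of imide 11 | C=C(C)[C@H](O[Si](C)(C)C(C)(C)C)C/C=C(\OB(CCCC)CCCC)N1[C@@H](Cc2ccccc2)COC1=O | intermediate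
18 | dibutylboron aldolate of 19 | CC(C)=CC[C@H](O[Si](CC)(CC)CC)[C@@H](OB(CCCC)CCCC)[C@H](C[C@@H](O[Si](C)(C)C(C)(C)C)C(C)=C)C(=O)N1[C@@H](Cc2ccccc2)COC1=O | intermediate
19 | syn-aldol imide: N-acyl (S)-4-benzyloxazolidinone with C20 (S) bearing the C21–C22(OTBS)–isopropenyl branch, C18 (S) carbinol, C10 (S) OTES and the prenyl-type chain | CC(C)=CC[C@H](O[Si](CC)(CC)CC)[C@@H](O)[C@H](C[C@@H](O[Si](C)(C)C(C)(C)C)C(C)=C)C(=O)N1[C@@H](Cc2ccccc2)COC1=O | intermediate
20 | β-keto imide (C18 ketone; 10S, 20S, 22R) | CC(C)=CC[C@H](O[Si](CC)(CC)CC)C(=O)[C@H](C[C@@H](O[Si](C)(C)C(C)(C)C)C(C)=C)C(=O)N1[C@@H](Cc2ccccc2)COC1=O | intermediate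
21 | tertiary alcohol imide (C18 with methyl and hydroxyl; 10S, 18S, 20S, 22R) | CC(C)=CC[C@H](O[Si](CC)(CC)CC)[C@@](C)(O)[C@H](C[C@@H](O[Si](C)(C)C(C)(C)C)C(C)=C)C(=O)N1[C@@H](Cc2ccccc2)COC1=O | intermediate
22 | bromotetrahydropyranyl imide: C20 carries the 3-bromo-2,2,6-trimethyl-5-(triethylsilyloxy)tetrahydropyran-6-yl group (10S, 12S, 18S, 20S, 22R) | O=C([C@@H](C[C@@H](O[Si](C)(C)C(C)(C)C)C(C)=C)[C@]1(C)OC(C)(C)[C@@H](Br)C[C@@H]1O[Si](CC)(CC)CC)N2[C@@H](Cc3ccccc3)COC2=O | intermediate
23 | primary alcohol (C5 as CH2OH; 10S, 12S, 18S, 20R, 22R) | OC[C@@H](C[C@@H](O[Si](C)(C)C(C)(C)C)C(C)=C)[C@]1(C)OC(C)(C)[C@@H](Br)C[C@@H]1O[Si](CC)(CC)CC | intermediate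
24 | pyranyl 5-methylhex-5-enal, the cyclisation substrate (10S, 12S, 18S, 20S, 22R) | O=C[C@@H](C[C@@H](O[Si](C)(C)C(C)(C)C)C(C)=C)[C@]1(C)OC(C)(C)[C@@H](Br)C[C@@H]1O[Si](CC)(CC)CC | intermediate
25 | pyranyl 3-methylenecyclohexanol (5S, 10S, 12S, 18S, 20R, 22R) | O[C@H]1CC(=C)[C@H](O[Si](C)(C)C(C)(C)C)C[C@H]1[C@]2(C)OC(C)(C)[C@@H](Br)C[C@@H]2O[Si](CC)(CC)CC | intermediate
26 | diol with free C5 and C10 hydroxyls and C22 OTBS | O[C@H]1CC(=C)[C@H](O[Si](C)(C)C(C)(C)C)C[C@H]1[C@]2(C)OC(C)(C)[C@@H](Br)C[C@@H]2O | intermediate
27 | bridged alkylmercuric trifluoroacetate (mercury on C8) | O[C@H]1C[C@@]2(C[Hg]OC(=O)C(F)(F)F)O[C@H]3C[C@H](Br)C(C)(C)O[C@@]3(C)[C@@H]1C[C@H]2O[Si](C)(C)C(C)(C)C | intermediate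
28 | bridged tricyclic alcohol with free C5 hydroxyl and C22 OTBS (5S, 7R, 10S, 12S, 18S, 20R, 22R) | O[C@H]1C[C@@]2(C)O[C@H]3C[C@H](Br)C(C)(C)O[C@@]3(C)[C@@H]1C[C@H]2O[Si](C)(C)C(C)(C)C | intermediate
29 | C5 acetate with C22 OTBS | CC(=O)O[C@H]1C[C@@]2(C)O[C@H]3C[C@H](Br)C(C)(C)O[C@@]3(C)[C@@H]1C[C@H]2O[Si](C)(C)C(C)(C)C | intermediate
30 | CNP0247588.2 (5S, 7R, 10S, 12S, 18S, 20R, 22R) | CC(=O)O[C@H]1C[C@@]2(C)O[C@H]3C[C@H](Br)C(C)(C)O[C@@]3(C)[C@@H]1C[C@H]2O | target

Total step count: 19. Longest linear sequence: 16 steps (steps 1–5 and 9–19); steps 6–8 make the second fragment.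

Steps most likely to fail

Step 15. The closure may leave the concerted pathway for an open zwitterion or a boat, which would lose facial control at C5 and give the equatorial alcohol. The fallback sets out from 24: the cyclisation mixture of 25 and its equatorial C5 epimer F1 would be oxidised with Dess–Martin periodinane (NaHCO3, CH2Cl2) to the 3-methylenecyclohexanone F2. Reduction with LiBH(s-Bu)3 in THF at −78 °C should then deliver hydride along the equatorial direction and give the axial alcohol cis to the C20 substituent, which comes back to the route at 25.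

Step 12. Three processes could compete: poor facial selectivity at C12, five-membered closure by attack at C12 (bromine then ends on C14), and bromination of the isopropenyl alkene. The fallback sets out from 21 and separates ring closure from bromine introduction. Reversible, thermodynamically controlled oxymercuration with Hg(OCOCF3)2 in MeNO2 at 0 °C, followed by aq. KBr, should give the alkylmercuric bromide F3 as the Markovnikov six-membered ether with the C12–Hg bond equatorial. Brominolysis of the C–Hg bond with LiBr and Br2 in pyridine under O2 in the dark proceeds with retention and would come back to the route at 22.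

Step 11. The methyl nucleophile may attack the imide carbonyls, the tertiary alkoxide may cyclise onto the oxazolidinone or undergo retro-aldol cleavage, or the hindered ketone may not convert. The fallback sets out from 19 and removes the auxiliary before the methyl addition:
- LiBH4 (MeOH, Et2O, 0 °C) would give the diol F4.
- Bu2SnO (toluene, reflux) and then PMBCl with Bu4NI would protect the primary hydroxyl as the p-methoxybenzyl ether F5.
- Dess–Martin oxidation would give the ketone F6.
- MeMgBr in CH2Cl2–Et2O at −78 °C should add anti to the C21 branch through the six-membered chelate between the ketone and the C5 benzyl-type ether (again the Felkin–Anh face for the C10 silyloxy group), giving the tertiary alcohol F7.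
- TBCO in MeNO2 would close the bromotetrahydropyran F8.
- DDQ (CH2Cl2, pH 7 buffer) would remove the p-methoxybenzyl group, which comes back to the route at 23.

Further compounds
F1 | step 15 | equatorial C5 epimer of 25 | O[C@@H]1CC(=C)[C@H](O[Si](C)(C)C(C)(C)C)C[C@H]1[C@]2(C)OC(C)(C)[C@@H](Br)C[C@@H]2O[Si](CC)(CC)CC
F2 | step 15 | pyranyl 3-methylenecyclohexanone (C5 ketone) | O=C1CC(=C)[C@H](O[Si](C)(C)C(C)(C)C)C[C@H]1[C@]2(C)OC(C)(C)[C@@H](Br)C[C@@H]2O[Si](CC)(CC)CC
F3 | step 12 | tetrahydropyranyl imide with bromomercurio group on C12 | O=C([C@@H](C[C@@H](O[Si](C)(C)C(C)(C)C)C(C)=C)[C@]1(C)OC(C)(C)[C@@H]([Hg]Br)C[C@@H]1O[Si](CC)(CC)CC)N2[C@@H](Cc3ccccc3)COC2=O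
F4 | step 11 | 1,3-diol from reductive cleavage of 19 (C5 CH2OH, C18 carbinol) | CC(C)=CC[C@H](O[Si](CC)(CC)CC)[C@@H](O)[C@H](C[C@@H](O[Si](C)(C)C(C)(C)C)C(C)=C)CO
F5 | step 11 | primary p-methoxybenzyl ether of F4 | CC(C)=CC[C@H](O[Si](CC)(CC)CC)[C@@H](O)[C@H](C[C@@H](O[Si](C)(C)C(C)(C)C)C(C)=C)COCc1ccc(OC)cc1
F6 | step 11 | C18 ketone with C5 p-methoxybenzyl ether | CC(C)=CC[C@H](O[Si](CC)(CC)CC)C(=O)[C@H](C[C@@H](O[Si](C)(C)C(C)(C)C)C(C)=C)COCc1ccc(OC)cc1
F7 | step 11 | tertiary alcohol (18S) with C5 p-methoxybenzyl ether | CC(C)=CC[C@H](O[Si](CC)(CC)CC)[C@@](C)(O)[C@H](C[C@@H](O[Si](C)(C)C(C)(C)C)C(C)=C)COCc1ccc(OC)cc1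
F8 | step 11 | bromotetrahydropyran with C5 p-methoxybenzyl ether | COc1ccc(COC[C@@H](C[C@@H](O[Si](C)(C)C(C)(C)C)C(C)=C)[C@]2(C)OC(C)(C)[C@@H](Br)C[C@@H]2O[Si](CC)(CC)CC)cc1
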